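Remark on the chemistry (assumption): the sulfate groups are written as hydrogen sulfates, as in the target SMILES; 16 and 17 would be handled as their potassium salts, and the acid form of 17 is released only at the end by cold cation exchange.

## Analysis of the target

The target is a flavonol, a 2-aryl-3-oxy-4H-chromen-4-one. Ring A (C4a, C5–C8, C8a) carries oxygen at C5 and C7. Ring C (O1, C2, C3, C4) carries the carbonyl at C4 and oxygen at C3. Ring B, bonded to C2, is 3',4'-dioxygenated. Three of the five peripheral oxygens (O3, O7, O4') are hydrogen sulfate monoesters, and O5 and O3' are free hydroxyls. The molecule has no stereocentre, so any stereocentre made on the way is temporary and its configuration is irrelevant. The sulfate monoesters are polyanionic, water-soluble, acid-labile and cannot be purified on silica, so they must be installed at the very end, and whatever follows them must be neutral. The difficulty is regiochemical: O5 is set apart by its hydrogen bond to the C4 carbonyl, but O3' and O4' are neighbours of similar reactivity and can only be told apart by a protecting-group pattern laid down at the start. The strategy rests on ring A: it is a phloroglucinol ring, so C4a lies ortho or para to three oxygens (O1, O5, O7) and is strongly nucleophilic. The C4–C4a bond can therefore be closed by acylation once O1, C2, C3 and O3 hang from ring A as a chain. Before closure ring A is symmetrical, so both carbons ortho to O1 are the same.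

## Retrosynthetic reasoning

17 back to 16. The last bond cut is the benzyl C–O bond at O3'. O3' must stay masked while the sulfates go on, and its unmasking must not touch sulfate esters. A benzyl ether answers both, because hydrogenolysis is neutral and leaves O–S bonds and the chromenone alone.

16 back to 15. The three O–S bonds at O3, O7 and O4' are cut together. In 15 the hydroxyls at O3, O5, O7 and O4' are free and O3' is benzylated. The forward step must sulfate three of the four, and the selectivity comes from the structure: O5 is chelated to the C4 carbonyl and is the least nucleophilic oxygen.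

15 back to 13 (through 14). No skeletal bond is cut here; the C2–C3 unsaturation is removed. Ring C is much easier to close at the saturated level, and a dihydroflavonol that already holds O3 needs only a two-electron oxidation to become the pyranone. The forward step removes both temporary stereocentres.

13 back to 12. The three free phenols at O5, O7 and O4' are masked as allyl ethers. Allyl is chosen because its removal by palladium-catalysed allyl transfer leaves the benzyl ether at O3' intact. That orthogonality is what marks O3' as the one oxygen that stays protected through sulfation. Two identical ethers on ring A keep that ring symmetrical.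

12 back to 9 (through 10 and 11). This is the key disconnection, at C4–C4a. Cutting here turns C4 into a carboxyl carbon and C4a into an unsubstituted ring carbon flanked by two oxygens. The alternative cut at O1–C8a would demand a leaving group on ring A and a later exchange for oxygen. The cut at C4–C4a instead uses the natural polarity of a phloroglucinol ether, and because ring A of 9 is symmetrical there is no regiochemical question. The forward reaction must activate the acid without ionising the benzylic C–O bond.

9 back to 8, then to 7 and 2. The acid comes from its methyl ester 8. In 8 the ether bond between O1 and the benzylic carbon (the future C2) is cut, giving the phenol 2 and the glycidic ester 7. The epoxide supplies the electrophilic benzylic carbon and, in the same event, frees the oxygen that becomes O3. The forward step needs attack at the benzylic carbon and not at the carbon next to the ester.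

7 back to 5 and 6. The epoxide is cut at the bond between the future C2 and C3 and at one C–O bond. This is a glycidic ester condensation of the aldehyde 5 with the chloroester 6. One step thus brings in C3, its oxygen and the carboxyl carbon that becomes C4.

5 back to 4 and 3; 2 back to 1. Only O-alkyl bonds are cut. In 3 the hydroxyl para to the formyl group is the more acidic, so allyl goes on O4 first and benzyl on O3 second, which fixes the O3'/O4' distinction at the outset. The phenol 2 is the bis-allyl ether of 1.

## Alternatives that were turned down

Alternative 1: The disconnection is at O1–C8a. Ring A enters as a 2,4,6-trifluorophenyl ketone in the diketone A2. With a carbonate base in a dipolar aprotic solvent, the enolate oxygen on the ring B side displaces an ortho fluorine by addition–elimination and closes ring C as A1. In its favour, the closure is intramolecular, base-mediated and acid-free, and it gives the pyranone oxidation level directly with O3 in place. On the certainty of the ring closure itself it is probably stronger than the chosen route, and it needs no dehydrogenation. Against it, A1 carries fluorine where the target has O5 and O7. Two further C–F to C–O substitutions are needed. The second has to occur on a ring already deactivated by the first alkoxy group, and both compete with alkoxide addition at C2 of the pyranone. A2 is a 2-oxygenated 1,3-diketone that takes several acylation steps to build, and its acetal groups must come off in acid before sulfation. The chosen strategy takes all ring A oxygens from 1 and so avoids any oxygen-for-halogen exchange. It pays for this with an acid-mediated closure and one oxidation step.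

Alternative 2: The disconnection cuts C4a–C4, C4–C3 and O1–C2 at once. The iodophenol A4, carbon monoxide A6 and the arylacetylene A5 combine under palladium catalysis in a secondary amine to give A3. In its favour, this is the most convergent plan: two fragments of similar size, three bonds in one operation, and the aromatic chromenone directly. On convergence and on step count to the tricycle it is stronger than the chosen route. Against it, A3 has hydrogen at C3, and the target needs a sulfated oxygen there. O3 would have to be added afterwards by metalation and oxidation or by epoxidation of the C2–C3 bond of a poly-ether, an extra C–O bond formation with its own risk. The ynone intermediate can also close in the five-membered mode to an aurone. A4 needs iodination ortho to the hydroxyl and not between the two acetal oxygens, and the acetals again need acid. The chosen strategy carries O3 in from the glycidate, so that all five oxygens are in place when ring C closes.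

Alternative 3: The disconnection is at C3–C4. A triazolium-derived carbene with an amidine base adds to the aromatic aldehyde of the dialdehyde A8, and the resulting acyl anion equivalent attacks the aliphatic aldehyde to give A7. In its favour, A7 is the same kind of product as that of step 7, a dihydroflavonol with O3 in place. The conditions are catalytic, weakly basic and acid-free, so the benzylic ether is not at risk; on that point it is stronger. Against it, the acyl anion equivalent must form at an aldehyde that is flanked by two ortho oxygens and deactivated by three donors, the least favourable case. The aliphatic aldehyde is the more reactive towards the carbene, which invites the reverse benzoin or self-condensation. It is also α-aryl and α-aryloxy, so it enolises easily and would be hard to make and keep. The endgame from A7 is the same as from 12, so nothing is saved after the key step, and A8 is longer to reach than 9. The chosen strategy uses the innate polarity of a nucleophilic ring A carbon and an electrophilic carboxyl carbon, not umpolung at a hindered centre.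

Key step: step 7

## Route

Step 1
Reactants: 1 phloroglucinol
Product: 2 3,5-bis(allyloxy)phenol
Conditions: allyl bromide (2.0 equiv), K2CO3, DMF, 0 °C → rt; chromatography
Reagents that add atoms: allyl bromide, C=CCBr
Why: Williamson etherification; the reaction is statistical, carbonate in a dipolar aprotic solvent should favour O- over C-allylation, and the bis-ether should separate from the mono- and tris-ethers by polarity. It is placed first, where the material is cheap.

Step 2
Reactants: 3 3,4-dihydroxybenzaldehyde
Product: 4 4-(allyloxy)-3-hydroxybenzaldehyde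
Conditions: allyl bromide (1.05 equiv), NaHCO3, NaI (cat.), DMF, 40 °C
Reagents that add atoms: allyl bromide, C=CCBr
Why: Williamson etherification; the hydroxyl para to the formyl group is the more acidic, so the weak base should ionise and alkylate it selectively.

Step 3
Reactants: 4 4-(allyloxy)-3-hydroxybenzaldehyde
Product: 5 4-(allyloxy)-3-(benzyloxy)benzaldehyde
Conditions: BnBr, K2CO3, DMF, rt
Reagents that add atoms: benzyl bromide, BrCc1ccccc1
Why: Williamson etherification of the one remaining phenol; this fixes benzyl on the future O3' and allyl on the future O4'.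

Step 4
Reactants: 5 4-(allyloxy)-3-(benzyloxy)benzaldehyde, 6 methyl chloroacetate
Product: 7 methyl (2R*,3S*)-3-[4-(allyloxy)-3-(benzyloxy)phenyl]oxirane-2-carboxylate (racemic trans-glycidate)
Conditions: NaOMe, MeOH, −10 °C → rt
Reagents that add atoms: none
Why: Darzens glycidic ester condensation: the chloroacetate enolate adds to the aldehyde and the alkoxide displaces chloride. The trans epoxide is expected to predominate, but the configuration does not matter because both carbons become sp2 in step 9; methoxide matches the methyl ester.

Step 5
Reactants: 7 methyl (2R*,3S*)-3-[4-(allyloxy)-3-(benzyloxy)phenyl]oxirane-2-carboxylate, 2 3,5-bis(allyloxy)phenol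
Product: 8 methyl (2R*,3R*)-3-[3,5-bis(allyloxy)phenoxy]-3-[4-(allyloxy)-3-(benzyloxy)phenyl]-2-hydroxypropanoate (racemic)
Conditions: Cs2CO3 (0.5 equiv), DMF, 60 °C
Reagents that add atoms: none
Why: SN2 opening of an epoxide by a phenoxide; C3 is benzylic and activated by the para-alkoxyaryl group, whereas C2 next to the ester is a poor site, so attack at C3 is expected. Inversion should give the (2R*,3R*) isomer, but either diastereomer serves; the alkoxide formed re-deprotonates the phenol, so the base need not be stoichiometric.

Step 6
Reactants: 8 methyl (2R*,3R*)-3-[3,5-bis(allyloxy)phenoxy]-3-[4-(allyloxy)-3-(benzyloxy)phenyl]-2-hydroxypropanoate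
Product: 9 (2R*,3R*)-3-[3,5-bis(allyloxy)phenoxy]-3-[4-(allyloxy)-3-(benzyloxy)phenyl]-2-hydroxypropanoic acid (racemic)
Conditions: LiOH, THF–H2O, 0 °C → rt; then 1 M HCl to pH 3, 0 °C
Reagents that add atoms: lithium hydroxide, [Li+].[OH-]
Why: Ester saponification; an α-hydroxy ester hydrolyses fast at low temperature, which should leave no room for β-elimination of the aryloxide, and the brief cold acidification should not touch the benzylic ether.

Step 7
Reactants: 9 (2R*,3R*)-3-[3,5-bis(allyloxy)phenoxy]-3-[4-(allyloxy)-3-(benzyloxy)phenyl]-2-hydroxypropanoic acid
Product: 12 (2R*,3R*)-5,7-bis(allyloxy)-2-[4-(allyloxy)-3-(benzyloxy)phenyl]-3-hydroxychroman-4-one (racemic), via mixed trifluoroacetic anhydride 10 (not isolated), via 3-O-trifluoroacetyl chromanone 11 (not isolated)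
Conditions: (CF3CO)2O (3 equiv), CH2Cl2, 0 °C → rt; then aq. NaHCO3–MeOH, 0 °C
Reagents that add atoms: none
Why: Trifluoroacetic anhydride first esterifies the C2 hydroxyl and turns the carboxyl group into the acyl trifluoroacetate 10, a mixed anhydride polarised further by the trifluoroacetic acid set free. The ring A carbon ortho to the ether oxygen, which is also ortho to one allyloxy group and para to the other, attacks the acyl carbon; loss of trifluoroacetate and of the ring proton gives the aryl ketone 11 and with it the C4–C4a bond. This is an intramolecular Friedel–Crafts acylation of the kind that closes 3-aryloxypropanoic acids to chroman-4-ones, and a 1,3,5-trioxygenated benzene should be reactive enough to need no Lewis acid. Ring C closes in the 6-exo-trig mode, with the acyl C=O outside the new six-membered ring. No stereocentre is created: C2 and C3 come from 9, the 2,3-trans isomer is expected from the anti acid and is also the more stable one if C3 epimerises, and both centres vanish in step 9. Site selectivity needs no control, because ring A of 9 is symmetrical and its two carbons ortho to the ether oxygen are equivalent, while the third free carbon, para to that oxygen, cannot reach the acyl group. The real demand is chemoselectivity: the benzylic C–O bond to ring A must not ionise, and the electron-withdrawing trifluoroacetoxy and acyl groups on the neighbouring carbon, the low temperature and the absence of any acid stronger than CF3CO2H are what should hold it. Cold aqueous NaHCO3 in methanol then hydrolyses the labile trifluoroacetate 11 to the free C3 alcohol 12.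

Step 8
Reactants: 12 (2R*,3R*)-5,7-bis(allyloxy)-2-[4-(allyloxy)-3-(benzyloxy)phenyl]-3-hydroxychroman-4-one
Product: 13 (2R*,3R*)-2-[3-(benzyloxy)-4-hydroxyphenyl]-3,5,7-trihydroxychroman-4-one (racemic)
Conditions: Pd(PPh3)4 (5 mol%), morpholine, THF, rt, degassed
Reagents that add atoms: none
Why: Tsuji–Trost-type allyl transfer: zerovalent palladium ionises each aryl allyl ether to a π-allyl complex and a phenoxide, and morpholine captures the allyl group. The benzyl ether, the ketone and the C3 hydroxyl should be untouched.

Step 9
Reactants: 13 (2R*,3R*)-2-[3-(benzyloxy)-4-hydroxyphenyl]-3,5,7-trihydroxychroman-4-one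
Product: 15 2-[3-(benzyloxy)-4-hydroxyphenyl]-3,5,7-trihydroxy-4H-chromen-4-one, via chromane-3,4-dione 14 (not isolated)
Conditions: I2 (1.1 equiv), KOAc, AcOH, reflux
Reagents that add atoms: none
Why: Iodine–acetate dehydrogenation of a dihydroflavonol: iodine oxidises the enediol tautomer to the 3,4-dione 14, which enolises through the acidic benzylic C2–H to the aromatic pyranone. Acetate buffers the HI, so the benzyl ether should survive; both temporary stereocentres are erased here.

Step 10
Reactants: 15 2-[3-(benzyloxy)-4-hydroxyphenyl]-3,5,7-trihydroxy-4H-chromen-4-one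
Product: 16 2-[3-(benzyloxy)-4-(sulfooxy)phenyl]-5-hydroxy-4-oxo-4H-chromene-3,7-diyl bis(hydrogen sulfate)
Conditions: SO3·NMe3 (excess), Et3N, DMF, 60 °C; size-exclusion chromatography, K+ exchange
Reagents that add atoms: sulfur trioxide–trimethylamine complex, C[N+](C)(C)S(=O)(=O)[O-]
Why: O-sulfation with an amine–sulfur trioxide complex; O7 and O4' are ordinary phenols and O3 is an acidic enolic hydroxyl, so all three should react. O5 is held in a six-membered hydrogen bond to the C4 carbonyl and should stay free, and O3' is blocked as its benzyl ether.

Step 11
Reactants: 16 2-[3-(benzyloxy)-4-(sulfooxy)phenyl]-5-hydroxy-4-oxo-4H-chromene-3,7-diyl bis(hydrogen sulfate)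
Product: 17 quercetin 3,4',7-tris(hydrogen sulfate), 5-hydroxy-2-[3-hydroxy-4-(sulfooxy)phenyl]-4-oxo-4H-chromene-3,7-diyl bis(hydrogen sulfate)
Conditions: H2 (1 atm), Pd/C, MeOH–H2O, rt; then sulfonic acid resin (H+ form), 0 °C, freeze-drying
Reagents that add atoms: none
Why: Hydrogenolysis of a benzyl aryl ether; sulfate monoesters and the chromenone C2–C3 bond are inert under these neutral conditions, so only O3' should be unmasked.

## Compound list

1 | phloroglucinol (benzene-1,3,5-triol) | Oc1cc(O)cc(O)c1 | starting material
2 | 3,5-bis(allyloxy)phenol | Oc1cc(OCC=C)cc(OCC=C)c1 | intermediate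
3 | 3,4-dihydroxybenzaldehyde | O=Cc1ccc(O)c(O)c1 | starting material
4 | 4-(allyloxy)-3-hydroxybenzaldehyde | O=Cc1ccc(OCC=C)c(O)c1 | intermediate
5 | 4-(allyloxy)-3-(benzyloxy)benzaldehyde | O=Cc1ccc(OCC=C)c(OCc2ccccc2)c1 | intermediate
6 | methyl chloroacetate | COC(=O)CCl | starting material
7 | methyl (2R*,3S*)-3-[4-(allyloxy)-3-(benzyloxy)phenyl]oxirane-2-carboxylate (racemic, trans; one enantiomer drawn) | COC(=O)[C@@H]1O[C@H]1c1ccc(OCC=C)c(OCc2ccccc2)c1 | intermediate
8 | methyl (2R*,3R*)-3-[3,5-bis(allyloxy)phenoxy]-3-[4-(allyloxy)-3-(benzyloxy)phenyl]-2-hydroxypropanoate (racemic; one enantiomer drawn) | COC(=O)[C@H](O)[C@H](Oc1cc(OCC=C)cc(OCC=C)c1)c1ccc(OCC=C)c(OCc2ccccc2)c1 | intermediate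
9 | (2R*,3R*)-3-[3,5-bis(allyloxy)phenoxy]-3-[4-(allyloxy)-3-(benzyloxy)phenyl]-2-hydroxypropanoic acid (racemic; one enantiomer drawn) | OC(=O)[C@H](O)[C@H](Oc1cc(OCC=C)cc(OCC=C)c1)c1ccc(OCC=C)c(OCc2ccccc2)c1 | intermediate
10 | (2R*,3R*)-3-[3,5-bis(allyloxy)phenoxy]-3-[4-(allyloxy)-3-(benzyloxy)phenyl]-2-(trifluoroacetoxy)propanoic trifluoroacetic anhydride (racemic; not isolated) | O=C(OC(=O)C(F)(F)F)[C@H](OC(=O)C(F)(F)F)[C@H](Oc1cc(OCC=C)cc(OCC=C)c1)c1ccc(OCC=C)c(OCc2ccccc2)c1 | intermediate
11 | (2R*,3R*)-5,7-bis(allyloxy)-2-[4-(allyloxy)-3-(benzyloxy)phenyl]-4-oxochroman-3-yl trifluoroacetate (racemic; not isolated) | O=C1c2c(OCC=C)cc(OCC=C)cc2O[C@H](c2ccc(OCC=C)c(OCc3ccccc3)c2)[C@H]1OC(=O)C(F)(F)F | intermediate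
12 | (2R*,3R*)-5,7-bis(allyloxy)-2-[4-(allyloxy)-3-(benzyloxy)phenyl]-3-hydroxychroman-4-one (racemic, 2,3-trans; one enantiomer drawn) | O=C1c2c(OCC=C)cc(OCC=C)cc2O[C@H](c2ccc(OCC=C)c(OCc3ccccc3)c2)[C@H]1O | intermediate
13 | (2R*,3R*)-2-[3-(benzyloxy)-4-hydroxyphenyl]-3,5,7-trihydroxychroman-4-one (racemic, 2,3-trans; one enantiomer drawn) | O=C1c2c(O)cc(O)cc2O[C@H](c2ccc(O)c(OCc3ccccc3)c2)[C@H]1O | intermediate
14 | 2-[3-(benzyloxy)-4-hydroxyphenyl]-5,7-dihydroxychromane-3,4-dione (racemic; not isolated) | O=C1C(=O)c2c(O)cc(O)cc2OC1c1ccc(O)c(OCc2ccccc2)c1 | intermediate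
15 | 2-[3-(benzyloxy)-4-hydroxyphenyl]-3,5,7-trihydroxy-4H-chromen-4-one | O=c1c(O)c(-c2ccc(O)c(OCc3ccccc3)c2)oc2cc(O)cc(O)c12 | intermediate
16 | 2-[3-(benzyloxy)-4-(sulfooxy)phenyl]-5-hydroxy-4-oxo-4H-chromene-3,7-diyl bis(hydrogen sulfate) | O=c1c(OS(=O)(=O)O)c(-c2ccc(OS(=O)(=O)O)c(OCc3ccccc3)c2)oc2cc(OS(=O)(=O)O)cc(O)c12 | intermediate
17 | quercetin 3,4',7-tris(hydrogen sulfate) | O=c1c(OS(=O)(=O)O)c(-c2ccc(OS(=O)(=O)O)c(O)c2)oc2cc(OS(=O)(=O)O)cc(O)c12 | target

## Step count and least certain steps

Total: 11 steps. Longest linear sequence: 10 steps (3 to 17 through steps 2–11); the ring A branch (step 1) joins at step 5.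

Step 7 (key step). The most likely failure is acid-promoted ionisation of the benzylic C–O bond. The para-allyloxy group of ring B stabilises the resulting cation, and the outcome would be fragmentation or C-alkylation of ring A. A second failure is trifluoroacetylation of the very electron-rich ring A by excess anhydride in competition with the ring closure. The fallback sets out from 9 and separates protection, activation and cyclisation so that no protic acid is present. Acetylation (Ac2O, pyridine) would give (2R*,3R*)-2-acetoxy-3-[3,5-bis(allyloxy)phenoxy]-3-[4-(allyloxy)-3-(benzyloxy)phenyl]propanoic acid F1. 1-Chloro-N,N,2-trimethylprop-1-en-1-amine in CH2Cl2 would convert it under neutral conditions into the acid chloride, (2R*,3R*)-2-acetoxy-3-[3,5-bis(allyloxy)phenoxy]-3-[4-(allyloxy)-3-(benzyloxy)phenyl]propanoyl chloride F2. AgOSO2CF3 with 2,6-di-tert-butylpyridine at −40 °C would generate the acyl triflate and close the ring to (2R*,3R*)-5,7-bis(allyloxy)-2-[4-(allyloxy)-3-(benzyloxy)phenyl]-4-oxochroman-3-yl acetate F3. K2CO3 (cat.) in MeOH at 0 °C would remove the acetate, and the route is rejoined at 12.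

Step 5. The phenoxide of 2 is ambident, so alkylation through a ring carbon may compete with O-alkylation. Attack at C2 of the epoxide, or base-induced decomposition of the electron-rich glycidate, may also lower the return. The fallback sets out from 7 and makes the same C–O bond by activating an alcohol and not by opening an epoxide. Acid-catalysed hydration (dilute H2SO4, THF–H2O, 0 °C) would open the epoxide at the benzylic carbon to methyl 3-[4-(allyloxy)-3-(benzyloxy)phenyl]-2,3-dihydroxypropanoate F4. A Mitsunobu etherification of F4 with 2 (PPh3, diisopropyl azodicarboxylate, toluene, 0 °C → rt) should then engage the benzylic hydroxyl, which is the one activated towards displacement, and the route is rejoined at 8.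

Step 9. Electrophilic iodination of ring A at C6 or C8 may compete with the oxidation, because after deallylation ring A is a free, highly activated resorcinol-type ring. The fallback sets out from 12, before the allyl groups are removed, and oxidises the C3 alcohol and not the C2–C3 bond. Dess–Martin periodinane (NaHCO3, CH2Cl2, rt) would give 5,7-bis(allyloxy)-2-[4-(allyloxy)-3-(benzyloxy)phenyl]chromane-3,4-dione F5. F5 should tautomerise through its acidic C2–H to 5,7-bis(allyloxy)-2-[4-(allyloxy)-3-(benzyloxy)phenyl]-3-hydroxy-4H-chromen-4-one F6. Deallylation of F6 with Pd(PPh3)4 and morpholine rejoins the route at 15.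

Step 10. Sulfation may stop short at the hydrogen-bonded and hindered O3 or run on to O5. Either course gives mixtures of polyanions that cannot be separated on silica. The fallback sets out from 15 and installs the sulfates as neutral diesters. 2,2,2-Trichloroethyl chlorosulfate with Et3N and 4-(dimethylamino)pyridine in THF would give 2-[3-(benzyloxy)-4-{[(2,2,2-trichloroethoxy)sulfonyl]oxy}phenyl]-5-hydroxy-4-oxo-4H-chromene-3,7-diyl bis(2,2,2-trichloroethyl) bis(sulfate) F7, which can be purified by ordinary chromatography. Reductive removal of the trichloroethyl groups with Zn and HCO2NH4 in MeOH rejoins the route at 16.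

Step 1. Over- and under-alkylation are built into a statistical etherification, and C-allylation of the phloroglucinol nucleus may add to the loss. The fallback sets out from 1 and reaches 2 by taking one group off, not by putting two on. Exhaustive allylation (excess allyl bromide, K2CO3, acetone, reflux) would give 1,3,5-tris(allyloxy)benzene F8. One allyl group is then removed with Pd(PPh3)4 and one equivalent of morpholine. The first cleavage gives a more electron-rich ring whose remaining ethers ionise more slowly, and unchanged F8 can be recycled. The route is rejoined at 2.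

## Further compounds

F1 | step 7 | (2R*,3R*)-2-acetoxy-3-[3,5-bis(allyloxy)phenoxy]-3-[4-(allyloxy)-3-(benzyloxy)phenyl]propanoic acid | OC(=O)[C@H](OC(C)=O)[C@H](Oc1cc(OCC=C)cc(OCC=C)c1)c1ccc(OCC=C)c(OCc2ccccc2)c1
F2 | step 7 | (2R*,3R*)-2-acetoxy-3-[3,5-bis(allyloxy)phenoxy]-3-[4-(allyloxy)-3-(benzyloxy)phenyl]propanoyl chloride | ClC(=O)[C@H](OC(C)=O)[C@H](Oc1cc(OCC=C)cc(OCC=C)c1)c1ccc(OCC=C)c(OCc2ccccc2)c1
F3 | step 7 | (2R*,3R*)-5,7-bis(allyloxy)-2-[4-(allyloxy)-3-(benzyloxy)phenyl]-4-oxochroman-3-yl acetate | O=C1c2c(OCC=C)cc(OCC=C)cc2O[C@H](c2ccc(OCC=C)c(OCc3ccccc3)c2)[C@H]1OC(C)=O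
F4 | step 5 | methyl 3-[4-(allyloxy)-3-(benzyloxy)phenyl]-2,3-dihydroxypropanoate (racemic, mixture of diastereomers) | COC(=O)C(O)C(O)c1ccc(OCC=C)c(OCc2ccccc2)c1
F5 | step 9 | 5,7-bis(allyloxy)-2-[4-(allyloxy)-3-(benzyloxy)phenyl]chromane-3,4-dione (racemic) | O=C1C(=O)c2c(OCC=C)cc(OCC=C)cc2OC1c1ccc(OCC=C)c(OCc2ccccc2)c1
F6 | step 9 | 5,7-bis(allyloxy)-2-[4-(allyloxy)-3-(benzyloxy)phenyl]-3-hydroxy-4H-chromen-4-one | O=c1c(O)c(-c2ccc(OCC=C)c(OCc3ccccc3)c2)oc2cc(OCC=C)cc(OCC=C)c12
F7 | step 10 | 2-[3-(benzyloxy)-4-{[(2,2,2-trichloroethoxy)sulfonyl]oxy}phenyl]-5-hydroxy-4-oxo-4H-chromene-3,7-diyl bis(2,2,2-trichloroethyl) bis(sulfate) | O=c1c(OS(=O)(=O)OCC(Cl)(Cl)Cl)c(-c2ccc(OS(=O)(=O)OCC(Cl)(Cl)Cl)c(OCc3ccccc3)c2)oc2cc(OS(=O)(=O)OCC(Cl)(Cl)Cl)cc(O)c12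
F8 | step 1 | 1,3,5-tris(allyloxy)benzene | C=CCOc1cc(OCC=C)cc(OCC=C)c1
A1 | alternative 1 | 2-[3-(benzyloxy)-4-(methoxymethoxy)phenyl]-5,7-difluoro-3-(methoxymethoxy)chromen-4-one | O=c1c(OCOC)c(-c2ccc(OCOC)c(OCc3ccccc3)c2)oc2cc(F)cc(F)c12
A2 | alternative 1 | 1-[3-(benzyloxy)-4-(methoxymethoxy)phenyl]-2-(methoxymethoxy)-3-(2,4,6-trifluorophenyl)propane-1,3-dione | COCOC(C(=O)c1ccc(OCOC)c(OCc2ccccc2)c1)C(=O)c1c(F)cc(F)cc1F
A3 | alternative 2 | 2-[3-(benzyloxy)-4-(methoxymethoxy)phenyl]-5,7-bis(methoxymethoxy)chromen-4-one | O=c1cc(-c2ccc(OCOC)c(OCc3ccccc3)c2)oc2cc(OCOC)cc(OCOC)c12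
A4 | alternative 2 | 2-iodo-3,5-bis(methoxymethoxy)phenol | Oc1cc(OCOC)cc(OCOC)c1I
A5 | alternative 2 | 2-(benzyloxy)-4-ethynyl-1-(methoxymethoxy)benzene | C#Cc1ccc(OCOC)c(OCc2ccccc2)c1
A6 | alternative 2 | carbon monoxide | [C-]#[O+]
A7 | alternative 3 | 2-[3-(benzyloxy)-4-(methoxymethoxy)phenyl]-3-hydroxy-5,7-bis(methoxymethoxy)chroman-4-one (racemic mixture of diastereomers) | O=C1c2c(OCOC)cc(OCOC)cc2OC(c2ccc(OCOC)c(OCc3ccccc3)c2)C1O
A8 | alternative 3 | 2-{1-[3-(benzyloxy)-4-(methoxymethoxy)phenyl]-2-oxoethoxy}-4,6-bis(methoxymethoxy)benzaldehyde (racemic) | O=CC(Oc1cc(OCOC)cc(OCOC)c1C=O)c1ccc(OCOC)c(OCc2ccccc2)c1
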